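Plan
1. Retrosynthesis: in each half the oxepane is cut at C4–C5 and at the ring-fusion bond C6–C7 (which also opens the cyclohexane), taking an isopropenyl C5=C6 out of a 5-alkyl-2,2-dimethylfuran-3(2H)-one. Further cuts are C8–C9 (furanone dienolate + terminal epoxide), C11–C6 (isopropenyl copper reagent + 2,3-epoxy alcohol) and C10=C11 (olefination or cross-metathesis).
2. Enabling feature: O1–C2(Me2)–C3(O)–C4 plus the O-bearing fusion carbon C7 form a masked vinylogous ester. Its C4=C7 bond adds photochemically to the alkene held by the tether C8–C11, closing the cyclohexane and a cyclobutane. The resulting C4–C7 bond, flanked by donor O1 and acceptor C3=O, is then cut, expanding the five-membered ring to the oxepane.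
3. Forward order: pent-4-enal supplies C11'–C12'–C12–C11. Its aldehyde end is grown into the left half (cyclohexane and cyclobutane in step 8, oxepane in step 9), then its vinyl end into the right half by the same sequence (steps 16 and 17).
4. Stereochemistry: C10'/C11' and C10/C11 come from Sharpless epoxidation (D-tartrate on the Z-alkenol, L-tartrate on the E-alkenol, which makes the halves epimeric at C10) and invertive epoxide opening. C6 and C7 come from the substrate-controlled cycloaddition and axial hydride delivery; C3 and C3' from CBS reduction.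
5. The free 3-OH is told apart from the 3'-acetate by timing: the left ketone is reduced and acetylated before the right ketone exists, and the right ketone is reduced last.

Key step: step 16

Remark: locants follow the biogenetic skeleton (right half O1, C2 = CMe2, C3 = CHOH, C4, C5, C6 = C–Me, C7 = CH–O, C8, C9, C10 = C(Me)OAc, C11, C12; left half primed); compounds 1, 4, 5, 18 and the reagents named are assumed commercial.

Step 1
Reactants: 1 3-hydroxy-3-methylbutan-2-one
Product: 3 2,2,5-trimethylfuran-3(2H)-one, via hydroxy diketone 2 (not isolated)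
Conditions: NaH (3 equiv), EtOAc, THF, 0 °C → reflux; then 2 M HCl, rt
Reagents that add atoms: ethyl acetate CCOC(C)=O
Why: Claisen condensation of the ketone enolate with ethyl acetate gives the 1,3-diketone, whose tertiary hydroxyl adds to the distal carbonyl and dehydrates under acid (cyclodehydration of α'-hydroxy 1,3-diketones to 3(2H)-furanones).

Step 2
Reactants: 4 pent-4-enal; 5 ethyl 2-[bis(2,2,2-trifluoroethoxy)phosphoryl]propanoate
Product: 6 ethyl (2Z)-2-methylhepta-2,6-dienoate
Conditions: KN(SiMe3)2, 18-crown-6, THF, −78 °C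
Reagents that add atoms: none
Why: Still–Gennari olefination; the electron-poor phosphonate under dissociating conditions eliminates from the kinetic adduct and should give the (Z)-trisubstituted enoate.

Step 3
Reactants: 6 ethyl (2Z)-2-methylhepta-2,6-dienoate
Product: 7 (2Z)-2-methylhepta-2,6-dien-1-ol
Conditions: iBu2AlH (2.2 equiv), CH2Cl2, −78 → 0 °C; aq. potassium sodium tartrate
Reagents that add atoms: none
Why: 1,2-reduction of the enoate by the aluminium hydride should give the allylic alcohol with the alkene geometry unchanged.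

Step 4
Reactants: 7 (2Z)-2-methylhepta-2,6-dien-1-ol
Product: 8 [(2R,3S)-3-(but-3-en-1-yl)-2-methyloxiran-2-yl]methanol
Conditions: Ti(OiPr)4 (10 mol%), D-(−)-diethyl tartrate (12 mol%), tBuOOH, 4 Å molecular sieves, CH2Cl2, −20 °C
Reagents that add atoms: tert-butyl hydroperoxide CC(C)(C)OO
Why: Sharpless asymmetric epoxidation; the D-tartrate complex should epoxidise the (Z)-2-methyl allylic alcohol on the face that gives the (2R,3S)-epoxide (sets C10'), while the remote vinyl group has no directing hydroxyl and stays.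

Step 5
Reactants: 8 [(2R,3S)-3-(but-3-en-1-yl)-2-methyloxiran-2-yl]methanol
Product: 9 (2S,3S)-2-methyl-3-(prop-1-en-2-yl)hept-6-ene-1,2-diol
Conditions: CH2=C(Me)MgBr (4 equiv), CuI (20 mol%), THF, −30 → 0 °C; aq. NH4Cl
Reagents that add atoms: isopropenylmagnesium bromide CC(=C)[Mg]Br
Why: Copper-catalysed Grignard opening of a 2,3-epoxy alcohol; C2 is fully substituted, so the isopropenyl group should enter at C3 with inversion (sets C11') and leave the C10' oxygen in place.

Step 6
Reactants: 9 (2S,3S)-2-methyl-3-(prop-1-en-2-yl)hept-6-ene-1,2-diol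
Product: 11 (2S)-2-methyl-2-[(3S)-2-methylhepta-1,6-dien-3-yl]oxirane, via primary tosylate 10 (not isolated)
Conditions: TsCl, Et3N, Bu2SnO (5 mol%), CH2Cl2, 0 °C → rt; then K2CO3, MeOH, 0 °C
Reagents that add atoms: none
Why: Tin-acetal-directed sulfonylation of the primary hydroxyl, then 3-exo-tet closure by the tertiary alkoxide; the C10' oxygen is kept, so the configuration is retained.

Step 7
Reactants: 11 (2S)-2-methyl-2-[(3S)-2-methylhepta-1,6-dien-3-yl]oxirane; 3 2,2,5-trimethylfuran-3(2H)-one
Product: 14 (3R,4S)-1-(5,5-dimethyl-4-oxo-4,5-dihydrofuran-2-yl)-3-methyl-4-(prop-1-en-2-yl)oct-7-en-3-yl acetate, via lithium dienolate 12 (not isolated), via lithium alkoxide 13 (not isolated)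
Conditions: 3, LiN(iPr)2, THF, −78 °C; then 11, LiClO4, −78 → 0 °C; then Ac2O, 4-(dimethylamino)pyridine (cat.), 0 °C → rt
Reagents that add atoms: acetic anhydride CC(=O)OC(C)=O
Why: The γ-dienolate of the vinylogous ester (the 5-methyl group is its only enolisable position) should alkylate at its exocyclic carbon with the unhindered CH2 end of the 2,2-disubstituted epoxide (salt-assisted enolate–epoxide opening), and acetylation in the flask stops the tertiary alkoxide from adding to the furanone.

Step 8
Reactants: 14 (3R,4S)-1-(5,5-dimethyl-4-oxo-4,5-dihydrofuran-2-yl)-3-methyl-4-(prop-1-en-2-yl)oct-7-en-3-yl acetate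
Product: 15 left photoadduct 8-(but-3-en-1-yl)-3,3,7,9-tetramethyl-4-oxo-2-oxatricyclo[5.4.0.0(1,5)]undecan-9-yl acetate (cis-anti-cis)
Conditions: hν (350 nm, Pyrex), degassed MeCN (0.005 M), rt
Reagents that add atoms: none
Why: Intramolecular enone–alkene [2+2] photocycloaddition of the vinylogous ester (the reaction of step 16, first run on the simpler half): 1,6-closure C7'–C6' forms the cyclohexane, C4'–C5' closes the cyclobutane, and a chair-like tether with C12' equatorial and C11'–H eclipsing the isopropenyl C=C should place the C6' methyl cis to the butenyl chain.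

Step 9
Reactants: 15 left photoadduct
Product: 17 (5aS,6S,7R,9aS)-6-(but-3-en-1-yl)-2,2,5a,7-tetramethyl-3-oxodecahydro-1-benzoxepin-7-yl acetate, via triethylsilyl enol ether 16 (not isolated)
Conditions: Et3SiH (3 equiv), Me3SiOTf (20 mol%), CH2Cl2, −78 → −40 °C; then 1 M HCl, THF, 0 °C
Reagents that add atoms: none
Why: Proposed new method: O-silylation of the C3' ketone makes the strained C4'–C7' bond, which has the O1' lone pair at one end and the silyloxy-carbenium at the other, a retro-aldol (donor–acceptor cyclobutane) bond that should heterolyse to a seven-membered cyclic oxocarbenium ion and a silyl enol ether, and Et3SiH then reduces the oxocarbenium ion by axial attack anti to the axial C6' methyl, which sets C7'–H trans to that methyl and regenerates silyl triflate; the closest known reactions are the acid-induced retro-aldol opening of 3-alkoxyenone photoadducts (de Mayo reaction) and the Et3SiH/Me3SiOTf reductive etherification of cyclic hemiketals to trans-fused oxepanes.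

Step 10
Reactants: 17 left oxepanone; 18 2-methylprop-2-enal
Product: 19 (5aS,6S,7R,9aS)-2,2,5a,7-tetramethyl-6-[(3E)-4-methyl-5-oxopent-3-en-1-yl]-3-oxodecahydro-1-benzoxepin-7-yl acetate
Conditions: 18 (10 equiv), second-generation Grubbs catalyst RuCl2(=CHPh)(PCy3)(H2IMes) (5 mol%), CH2Cl2, 40 °C
Reagents that add atoms: none
Why: Cross-metathesis of an unhindered terminal alkene with excess methacrolein, which barely homodimerises, should give the (E)-2-methyl enal under thermodynamic control; ketone, ether and ester are inert.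

Step 11
Reactants: 19 left enal
Product: 20 (3S,5aS,6S,7R,9aS)-3-hydroxy-6-[(3E)-5-hydroxy-4-methylpent-3-en-1-yl]-2,2,5a,7-tetramethyldecahydro-1-benzoxepin-7-yl acetate
Conditions: (R)-Me-CBS oxazaborolidine [(3aR)-1-methyl-3,3-diphenyltetrahydro-1H,3H-pyrrolo[1,2-c][1,3,2]oxazaborole] (20 mol%), catecholborane (3 equiv), toluene, −78 → −30 °C; then MeOH, aq. NaHCO3
Reagents that add atoms: none
Why: CBS reduction; the catalyst–borane complex reduces the enal 1,2 and delivers hydride to the C3' ketone on the face set by the catalyst, which tells the quaternary C2' from the C4' methylene and should give the (3'S)-alcohol.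

Step 12
Reactants: 20 left diol
Product: 21 (3S,5aS,6S,7R,9aS)-3-hydroxy-6-{2-[(2S,3S)-3-(hydroxymethyl)-3-methyloxiran-2-yl]ethyl}-2,2,5a,7-tetramethyldecahydro-1-benzoxepin-7-yl acetate
Conditions: Ti(OiPr)4 (20 mol%), L-(+)-diethyl tartrate (24 mol%), tBuOOH, 4 Å molecular sieves, CH2Cl2, −20 °C
Reagents that add atoms: tert-butyl hydroperoxide CC(C)(C)OO
Why: Sharpless asymmetric epoxidation under reagent control; L-tartrate on the (E)-alkenol should give the (2S,3S)-epoxide, which together with step 4 (D-tartrate, Z-alkenol) leads to the same C11 but the opposite C10 configuration in the two halves.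

Step 13
Reactants: 21 right epoxy alcohol
Product: 22 (3S,5aS,6S,7R,9aS)-6-[(3S,4R)-4,5-dihydroxy-4-methyl-3-(prop-1-en-2-yl)pentyl]-3-hydroxy-2,2,5a,7-tetramethyldecahydro-1-benzoxepin-7-yl acetate
Conditions: CH2=C(Me)MgBr (6 equiv), CuI (30 mol%), THF, −40 → −10 °C; aq. NH4Cl
Reagents that add atoms: isopropenylmagnesium bromide CC(=C)[Mg]Br
Why: As in step 5, the copper-catalysed opening should occur at the secondary epoxide carbon with inversion (sets C11); the hindered tertiary acetate should survive at low temperature.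

Step 14
Reactants: 22 right triol
Product: 24 (3S,5aS,6S,7R,9aS)-3-hydroxy-2,2,5a,7-tetramethyl-6-{(3S)-4-methyl-3-[(2R)-2-methyloxiran-2-yl]pent-4-en-1-yl}decahydro-1-benzoxepin-7-yl acetate, via primary tosylate 23 (not isolated)
Conditions: TsCl, Et3N, Bu2SnO (5 mol%), CH2Cl2, 0 °C → rt; then K2CO3, MeOH, 0 °C
Reagents that add atoms: none
Why: As in step 6; only the 1,2-diol forms the tin acetal, so the primary hydroxyl is sulfonylated in the presence of the isolated 3'-hydroxyl, and closure keeps the C10 oxygen.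

Step 15
Reactants: 24 right epoxide; 3 2,2,5-trimethylfuran-3(2H)-one
Product: 26 (3S,5aS,6S,7R,9aS)-6-[(3S,4S)-4-acetoxy-6-(5,5-dimethyl-4-oxo-4,5-dihydrofuran-2-yl)-4-methyl-3-(prop-1-en-2-yl)hexyl]-2,2,5a,7-tetramethyldecahydro-1-benzoxepine-3,7-diyl diacetate, via dilithium alkoxide 25 (not isolated)
Conditions: 3 (4.2 equiv), LiN(iPr)2 (4.0 equiv), THF, −78 °C; then 24, LiClO4, −78 → 0 °C; then Ac2O, 4-(dimethylamino)pyridine (cat.), 0 °C → rt
Reagents that add atoms: acetic anhydride CC(=O)OC(C)=O
Why: The salt-assisted enolate–epoxide opening of step 7 is repeated with the lithium dienolate of 3, made beforehand in the same way and kept in excess over the amide, so that one equivalent of it serves as the base for the 3'-hydroxyl and no free amide meets the tertiary acetate; the anhydride quench then acetylates both alkoxides of 25, so all three acetates of the target are in place.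

Step 16
Reactants: 26 right photo-substrate
Product: 27 right photoadduct (26 with furanone C4=C7 and isopropenyl C5=C6 joined into a cis-anti-cis 2-oxatricyclo[5.4.0.0(1,5)]undecan-4-one unit)
Conditions: hν (350 nm, Pyrex), degassed MeCN (0.005 M), rt
Reagents that add atoms: none
Why: Excitation of the vinylogous ester and intersystem crossing give a triplet enone that bonds from C7 to the internal alkene carbon C6 and then from C4 to C5 through a 1,4-biradical, so both new bonds arise in one photochemical operation. The closest known reaction type is the intramolecular enone–alkene [2+2] photocycloaddition of 5-alkenyl 3(2H)-furanones and other β-alkoxy enones (first stage of a de Mayo sequence), already run in step 8. The cyclohexane closes by 6-exo-trig attack of C7 on C6 across the four-atom tether C8–C11 (straight 1,6 closure), the cyclobutane by combination of the C4/C5 radical pair, necessarily cis-fused to both the furanone and the cyclohexane. C7 and C4 follow from these strain-enforced cis fusions (C4 is lost again in step 17), while C6 is set relative to C11 by a chair-like tether with C12 equatorial and the C11–H bond eclipsing the isopropenyl C=C (allylic strain), which puts the C6 methyl anti to C11–H, that is cis to the ethano chain. The step needs straight instead of crossed closure, secured by the tether length (the crossed mode would need a seven-membered ring), face selectivity, secured by C11, and chemoselectivity, secured because the furanone is the only chromophore above 300 nm and the isopropenyl group the only alkene within reach. The cyclobutane bond C4–C7 that is left carries donor O1 and acceptor C3=O and is the one cut next.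

Step 17
Reactants: 27 right photoadduct
Product: 29 (3S,5aS,6S,7R,9aS)-6-{2-[(5aS,6S,7S,9aS)-7-acetoxy-2,2,5a,7-tetramethyl-3-oxodecahydro-1-benzoxepin-6-yl]ethyl}-2,2,5a,7-tetramethyldecahydro-1-benzoxepine-3,7-diyl diacetate, via triethylsilyl enol ether 28 (not isolated)
Conditions: Et3SiH (3 equiv), Me3SiOTf (20 mol%), CH2Cl2, −78 → −40 °C; then 1 M HCl, THF, 0 °C
Reagents that add atoms: none
Why: Proposed new method: as in step 9, silylation of the C3 ketone should trigger heterolysis of the donor–acceptor bond C4–C7 (O1 push, silyloxy pull, relief of cyclobutane strain) to a ring-expanded cyclic oxocarbenium ion and a silyl enol ether, and Et3SiH should add axially to C7 anti to the axial C6 methyl, giving the trans-fused oxepane; the closest known reactions are the de Mayo retro-aldol opening of 3-alkoxyenone photoadducts and Et3SiH/Me3SiOTf reductive etherification.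

Step 18
Reactants: 29 right oxepanone
Product: 30 (3S,5aS,6S,7R,9aS)-6-{2-[(3S,5aS,6S,7S,9aS)-7-acetoxy-3-hydroxy-2,2,5a,7-tetramethyldecahydro-1-benzoxepin-6-yl]ethyl}-2,2,5a,7-tetramethyldecahydro-1-benzoxepine-3,7-diyl diacetate
Conditions: (R)-Me-CBS oxazaborolidine (20 mol%), catecholborane (2 equiv), toluene, −78 → −30 °C; then MeOH, aq. NaHCO3
Reagents that add atoms: none
Why: CBS reduction as in step 11 should set C3 (S) by catalyst control (quaternary C2 against the C4 methylene) and leave the three acetates untouched, so the only free hydroxyl is the one formed here.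

Compound list
1 | 3-hydroxy-3-methylbutan-2-one | CC(=O)C(C)(C)O | starting material
2 | 5-hydroxy-5-methylhexane-2,4-dione | CC(=O)CC(=O)C(C)(C)O | intermediate
3 | 2,2,5-trimethylfuran-3(2H)-one | CC1=CC(=O)C(C)(C)O1 | intermediate
4 | pent-4-enal | C=CCCC=O | starting material
5 | ethyl 2-[bis(2,2,2-trifluoroethoxy)phosphoryl]propanoate | CCOC(=O)C(C)P(=O)(OCC(F)(F)F)OCC(F)(F)F | starting material
6 | ethyl (2Z)-2-methylhepta-2,6-dienoate | CCOC(=O)/C(C)=C\CCC=C | intermediate
7 | (2Z)-2-methylhepta-2,6-dien-1-ol | OC/C(C)=C\CCC=C | intermediate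
8 | [(2R,3S)-3-(but-3-en-1-yl)-2-methyloxiran-2-yl]methanol | OC[C@@]1(C)O[C@H]1CCC=C | intermediate
9 | (2S,3S)-2-methyl-3-(prop-1-en-2-yl)hept-6-ene-1,2-diol | OC[C@@](C)(O)[C@H](C(C)=C)CCC=C | intermediate
10 | (2S,3S)-2-hydroxy-2-methyl-3-(prop-1-en-2-yl)hept-6-en-1-yl 4-methylbenzenesulfonate | Cc1ccc(cc1)S(=O)(=O)OC[C@@](C)(O)[C@H](C(C)=C)CCC=C | intermediate
11 | (2S)-2-methyl-2-[(3S)-2-methylhepta-1,6-dien-3-yl]oxirane | C1O[C@@]1(C)[C@H](C(C)=C)CCC=C | intermediate
12 | lithium 2,2-dimethyl-5-methylidene-2,5-dihydrofuran-3-olate | [Li+].[O-]C1=CC(=C)OC1(C)C | intermediate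
13 | lithium (3R,4S)-1-(5,5-dimethyl-4-oxo-4,5-dihydrofuran-2-yl)-3-methyl-4-(prop-1-en-2-yl)oct-7-en-3-olate | [Li+].CC1(C)OC(CC[C@@](C)([O-])[C@H](C(C)=C)CCC=C)=CC1=O | intermediate
14 | (3R,4S)-1-(5,5-dimethyl-4-oxo-4,5-dihydrofuran-2-yl)-3-methyl-4-(prop-1-en-2-yl)oct-7-en-3-yl acetate | CC1(C)OC(CC[C@@](C)(OC(C)=O)[C@H](C(C)=C)CCC=C)=CC1=O | intermediate
15 | left photoadduct: 8-(but-3-en-1-yl)-3,3,7,9-tetramethyl-4-oxo-2-oxatricyclo[5.4.0.0(1,5)]undecan-9-yl acetate, cis-anti-cis, 7-methyl cis to the butenyl chain and to the acetoxy group | CC1(C)O[C@@]23CC[C@@](C)(OC(C)=O)[C@@H](CCC=C)[C@]2(C)C[C@H]3C1=O | intermediate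
16 | triethylsilyl enol ether of 17 (C3'=C4') | CC1(C)O[C@H]2CC[C@@](C)(OC(C)=O)[C@@H](CCC=C)[C@]2(C)CC=C1O[Si](CC)(CC)CC | intermediate
17 | (5aS,6S,7R,9aS)-6-(but-3-en-1-yl)-2,2,5a,7-tetramethyl-3-oxodecahydro-1-benzoxepin-7-yl acetate | CC1(C)O[C@H]2CC[C@@](C)(OC(C)=O)[C@@H](CCC=C)[C@]2(C)CCC1=O | intermediate
18 | 2-methylprop-2-enal (methacrolein) | CC(=C)C=O | starting material
19 | (5aS,6S,7R,9aS)-2,2,5a,7-tetramethyl-6-[(3E)-4-methyl-5-oxopent-3-en-1-yl]-3-oxodecahydro-1-benzoxepin-7-yl acetate | CC1(C)O[C@H]2CC[C@@](C)(OC(C)=O)[C@@H](CC/C=C(\C)C=O)[C@]2(C)CCC1=O | intermediate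
20 | (3S,5aS,6S,7R,9aS)-3-hydroxy-6-[(3E)-5-hydroxy-4-methylpent-3-en-1-yl]-2,2,5a,7-tetramethyldecahydro-1-benzoxepin-7-yl acetate | CC1(C)O[C@H]2CC[C@@](C)(OC(C)=O)[C@@H](CC/C=C(\C)CO)[C@]2(C)CC[C@@H]1O | intermediate
21 | (3S,5aS,6S,7R,9aS)-3-hydroxy-6-{2-[(2S,3S)-3-(hydroxymethyl)-3-methyloxiran-2-yl]ethyl}-2,2,5a,7-tetramethyldecahydro-1-benzoxepin-7-yl acetate | CC1(C)O[C@H]2CC[C@@](C)(OC(C)=O)[C@@H](CC[C@@H]3O[C@@]3(C)CO)[C@]2(C)CC[C@@H]1O | intermediate
22 | (3S,5aS,6S,7R,9aS)-6-[(3S,4R)-4,5-dihydroxy-4-methyl-3-(prop-1-en-2-yl)pentyl]-3-hydroxy-2,2,5a,7-tetramethyldecahydro-1-benzoxepin-7-yl acetate | CC1(C)O[C@H]2CC[C@@](C)(OC(C)=O)[C@@H](CC[C@@H](C(C)=C)[C@@](C)(O)CO)[C@]2(C)CC[C@@H]1O | intermediate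
23 | primary 4-methylbenzenesulfonate of 22 | CC1(C)O[C@H]2CC[C@@](C)(OC(C)=O)[C@@H](CC[C@@H](C(C)=C)[C@@](C)(O)COS(=O)(=O)c3ccc(C)cc3)[C@]2(C)CC[C@@H]1O | intermediate
24 | (3S,5aS,6S,7R,9aS)-3-hydroxy-2,2,5a,7-tetramethyl-6-{(3S)-4-methyl-3-[(2R)-2-methyloxiran-2-yl]pent-4-en-1-yl}decahydro-1-benzoxepin-7-yl acetate | CC1(C)O[C@H]2CC[C@@](C)(OC(C)=O)[C@@H](CC[C@@H](C(C)=C)[C@]3(C)CO3)[C@]2(C)CC[C@@H]1O | intermediate
25 | dilithium bis-alkoxide (C10–O and C3'–O) of the epoxide-opened adduct of 24 and the lithium dienolate of 3 | [Li+].[Li+].CC1(C)O[C@H]2CC[C@@](C)(OC(C)=O)[C@@H](CC[C@@H](C(C)=C)[C@@](C)([O-])CCC3=CC(=O)C(C)(C)O3)[C@]2(C)CC[C@@H]1[O-] | intermediate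
26 | (3S,5aS,6S,7R,9aS)-6-[(3S,4S)-4-acetoxy-6-(5,5-dimethyl-4-oxo-4,5-dihydrofuran-2-yl)-4-methyl-3-(prop-1-en-2-yl)hexyl]-2,2,5a,7-tetramethyldecahydro-1-benzoxepine-3,7-diyl diacetate | CC1(C)O[C@H]2CC[C@@](C)(OC(C)=O)[C@@H](CC[C@@H](C(C)=C)[C@@](C)(OC(C)=O)CCC3=CC(=O)C(C)(C)O3)[C@]2(C)CC[C@@H]1OC(C)=O | intermediate
27 | right photoadduct: 26 with C4–C5 and C6–C7 formed; 2-oxatricyclo[5.4.0.0(1,5)]undecan-4-one unit, cis-anti-cis, 7-methyl cis to the ethano chain and trans to the 9-acetoxy group | CC1(C)O[C@H]2CC[C@@](C)(OC(C)=O)[C@@H](CC[C@@H]3[C@@](C)(OC(C)=O)CC[C@@]45OC(C)(C)C(=O)[C@@H]4C[C@@]35C)[C@]2(C)CC[C@@H]1OC(C)=O | intermediate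
28 | triethylsilyl enol ether of 29 (C3=C4) | CC1(C)O[C@H]2CC[C@@](C)(OC(C)=O)[C@@H](CC[C@@H]3[C@@](C)(OC(C)=O)CC[C@@H]4OC(C)(C)C(O[Si](CC)(CC)CC)=CC[C@@]34C)[C@]2(C)CC[C@@H]1OC(C)=O | intermediate
29 | (3S,5aS,6S,7R,9aS)-6-{2-[(5aS,6S,7S,9aS)-7-acetoxy-2,2,5a,7-tetramethyl-3-oxodecahydro-1-benzoxepin-6-yl]ethyl}-2,2,5a,7-tetramethyldecahydro-1-benzoxepine-3,7-diyl diacetate | CC1(C)O[C@H]2CC[C@@](C)(OC(C)=O)[C@@H](CC[C@@H]3[C@@](C)(OC(C)=O)CC[C@@H]4OC(C)(C)C(=O)CC[C@@]34C)[C@]2(C)CC[C@@H]1OC(C)=O | intermediate
30 | (3S,5aS,6S,7R,9aS)-6-{2-[(3S,5aS,6S,7S,9aS)-7-acetoxy-3-hydroxy-2,2,5a,7-tetramethyldecahydro-1-benzoxepin-6-yl]ethyl}-2,2,5a,7-tetramethyldecahydro-1-benzoxepine-3,7-diyl diacetate | CC(=O)O[C@H]1CC[C@]2(C)[C@H](CC[C@@](C)(OC(C)=O)[C@H]2CC[C@H]2[C@]3(C)CC[C@H](O)C(C)(C)O[C@H]3CC[C@]2(C)OC(C)=O)OC1(C)C | target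

Total step count: 18. Longest linear sequence: 17 (steps 2 to 18; step 1 makes reagent 3).

Steps most likely to fail

Step 9 (labelled). The silylated ketone may not trigger heterolysis of the C4'–C7' bond at low temperature, hydride may reach the oxocarbenium ion without face control, or the tertiary acetate may ionise under the Lewis acid. The fallback uses known chemistry in two stages. It sets out from 15: dilute aqueous HCl in THF at room temperature should effect the de Mayo-type retro-aldol opening with water as the nucleophile, as known for photoadducts of 3-alkoxy enones, and give hydroxy diketone F1. The seven-membered hemiketal of F1 is then reduced with Et3SiH and Me3SiOTf in CH2Cl2 at −78 °C, the standard reductive etherification that gives trans-fused oxepanes by axial hydride delivery, which comes back to the route at 17.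

Step 17 (labelled). The same processes are at risk, here in a triacetate that also carries a tertiary-alkyl ether in the left oxepane, so competing ionisation is more of a concern. The fallback is the same known two-stage detour. It sets out from 27: aqueous acid in THF should give hydroxy diketone F2, and reductive etherification (Et3SiH, Me3SiOTf, CH2Cl2, −78 °C) closes the right oxepane and comes back at 29.

Step 7. The delocalised dienolate may open the epoxide too slowly, so that proton transfer or addition of the tertiary alkoxide to the furanone (spiroketal formation) wins before acetylation. The fallback changes the nucleophile and moves furanone formation after the C–C bond. It sets out from 11: diketone 2, here isolated from step 1 by neutral work-up, is converted with LiN(iPr)2 (3 equiv) into its trilithium salt, whose terminal carbanion opens the epoxide at CH2 as β-diketone dianions are known to do. Mild acid work-up then cyclodehydrates the adduct to hydroxy furanone F3. Acetylation of the tertiary alcohol (Ac2O, Sc(OTf)3 cat., MeCN, −20 °C) comes back to the route at 14.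

Further compounds
F1 | step 9 | (1R,2S,3S)-2-(but-3-en-1-yl)-3-(4-hydroxy-4-methyl-3-oxopentyl)-1,3-dimethyl-4-oxocyclohexyl acetate | CC(C)(O)C(=O)CC[C@@]1(C)[C@H](CCC=C)[C@](C)(OC(C)=O)CCC1=O
F2 | step 17 | (3S,5aS,6S,7R,9aS)-6-{2-[(1S,2S,6S)-2-acetoxy-6-(4-hydroxy-4-methyl-3-oxopentyl)-2,6-dimethyl-5-oxocyclohexyl]ethyl}-2,2,5a,7-tetramethyldecahydro-1-benzoxepine-3,7-diyl diacetate | CC1(C)O[C@H]2CC[C@@](C)(OC(C)=O)[C@@H](CC[C@@H]3[C@@](C)(OC(C)=O)CCC(=O)[C@@]3(C)CCC(=O)C(C)(C)O)[C@]2(C)CC[C@@H]1OC(C)=O
F3 | step 7 | 5-[(3R,4S)-3-hydroxy-3-methyl-4-(prop-1-en-2-yl)oct-7-en-1-yl]-2,2-dimethylfuran-3(2H)-one | CC1(C)OC(CC[C@@](C)(O)[C@H](C(C)=C)CCC=C)=CC1=O
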